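**Retrosynthetic overview**
1. The allylic C17–O bond is made last: target 7 comes from the exocyclic 8(17)-alkene 6 by a transpositional allylic C–H acetoxylation (new step) that also moves the alkene to C7=C8.
2. Alkene 6 comes from diol 4 by 15-O-acetylation and dehydration of the equatorial 8α-OH toward C17.
3. Diol 4 comes from enal 2 by a catalyst-controlled conjugate reduction that sets C13 (S); enal 2 comes from sclareol 1 by oxidative 1,3-transposition (C15–O bond).
4. No ring is built: the trans-fused rings A and B, with C5, C9 and C10, are taken intact from (−)-sclareol.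

Assumption: labdane numbering is used throughout, and short-lived species (chromate esters, iminium ions, chlorosulfites, N-aluminium aldimines, η3-allylpalladium complexes) are named in the text but carry no number or label.

**Step 1**
Reactants: 1 (−)-sclareol
Product: 2 8α-hydroxylabd-13-en-15-al (13E/13Z mixture, about 2:1)
Conditions: pyridinium chlorochromate [C5H5NH][CrO3Cl] (3 equiv), 4 Å MS, CH2Cl2, rt, 12 h
Reagents that add atoms: pyridinium chlorochromate, [O-][Cr](=O)(=O)Cl.c1cc[nH+]cc1 (supplies the aldehyde oxygen)
Why: Babler–Dauben oxidative 1,3-transposition, in which the chromate ester of the tertiary allylic 13-OH undergoes a [3,3] shift to the primary C15 chromate that hexavalent chromium oxidises to the enal, while the non-allylic tertiary 8α-OH cannot be oxidised and both alkene isomers are usable because step 2 is enantioconvergent.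

**Step 2**
Reactants: 2 8α-hydroxylabd-13-en-15-al (13E/13Z mixture)
Product: 4 (13S)-labdane-8α,15-diol, via saturated hydroxy aldehyde 3 (not isolated)
Conditions: morpholinium salt of (S)-TRIP [(S)-3,3'-bis(2,4,6-triisopropylphenyl)-1,1'-binaphthyl-2,2'-diyl hydrogen phosphate] (20 mol%), Hantzsch ester (diethyl 2,6-dimethyl-1,4-dihydropyridine-3,5-dicarboxylate, 1.2 equiv), 1,4-dioxane, 50 °C, 24 h; then NaBH4, EtOH, 0 °C; recrystallise
Reagents that add atoms: none
Why: Asymmetric counteranion-directed iminium transfer hydrogenation, in which the E and Z iminium ions interconvert faster than hydride transfer so the chiral phosphate directs hydride to one face of C13 from either isomer and sets 13S at about 95:5 (this salt is the antipode of the one that gives (R)-citronellal from citral), after which NaBH4 reduces the aldehyde and recrystallisation raises the C13 purity.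

**Step 3**
Reactants: 4 (13S)-labdane-8α,15-diol
Product: 6 (13S)-labd-8(17)-en-15-yl acetate, via hydroxy acetate 5 (not isolated)
Conditions: Ac2O (1.2 equiv), pyridine, CH2Cl2, rt, 6 h; then SOCl2 (3 equiv), −78 °C, 1 h; AgNO3–SiO2 chromatography
Reagents that add atoms: acetic anhydride, CC(=O)OC(C)=O
Why: Selective acylation of the primary 15-OH (the hindered tertiary 8-OH does not react) followed by E2 dehydration of the equatorial 8α-chlorosulfite, which has no anti-periplanar ring hydrogen and so loses a C17 methyl hydrogen to give mainly the exocyclic alkene (about 85:15 over ring-alkene isomers, removed on silver nitrate silica).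

**Step 4**
Reactants: 6 (13S)-labd-8(17)-en-15-yl acetate
Product: 7 (13S)-labd-7-ene-15,17-diyl diacetate [(5S,9R,10S,13S), the target]
Conditions: Pd(OAc)2 (10 mol%), 4,5-diazafluoren-9-one (10 mol%), NaOAc (20 mol%), AcOH (20 equiv), 1,4-dioxane, O2 (1 atm), 60 °C, 36 h
Reagents that add atoms: acetic acid, CC(=O)O
Why: Proposed new method: aerobic palladium diacetate/4,5-diazafluoren-9-one allylic C–H acetoxylation, so far a linear-selective reaction of terminal monosubstituted alkenes, is extended to a hindered exocyclic 1,1-disubstituted alkene, where acetate-assisted cleavage of the axial C7–H on the open α face (methylene hydrogens are expected to be removed much faster than the C9 methine, as in stoichiometric formation of η3-allylpalladium complexes from methylenecycloalkanes) gives the C17–C8–C7 η3-allyl complex of divalent palladium, acetate then bonds to the unhindered C17 terminus to form the C–O bond and the trisubstituted C7=C8 alkene (the favoured allyl acetate, since C–O formation is reversible at zerovalent palladium until O2 reoxidises it), and the trisubstituted product binds palladium too weakly to be oxidised again; the closest known reactions are that terminal-alkene acetoxylation and the palladium diacetate/benzoquinone allylic acetoxylation of cycloalkenes, and no stereocentre is created.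

**Compound list**
1 | (−)-sclareol, (13R)-labd-14-ene-8α,13-diol [(5S,8R,9R,10S,13R)] | C=C[C@](C)(O)CC[C@H]1[C@](C)(O)CC[C@H]2C(C)(C)CCC[C@]12C | starting material
2 | 8α-hydroxylabd-13-en-15-al, 13E/13Z mixture (alkene geometry left open in the SMILES) | O=CC=C(C)CC[C@H]1[C@](C)(O)CC[C@H]2C(C)(C)CCC[C@]12C | intermediate
3 | (13S)-8α-hydroxylabdan-15-al | O=CC[C@@H](C)CC[C@H]1[C@](C)(O)CC[C@H]2C(C)(C)CCC[C@]12C | intermediate (not isolated)
4 | (13S)-labdane-8α,15-diol | OCC[C@@H](C)CC[C@H]1[C@](C)(O)CC[C@H]2C(C)(C)CCC[C@]12C | intermediate
5 | (13S)-8α-hydroxylabdan-15-yl acetate | CC(=O)OCC[C@@H](C)CC[C@H]1[C@](C)(O)CC[C@H]2C(C)(C)CCC[C@]12C | intermediate (not isolated)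
6 | (13S)-labd-8(17)-en-15-yl acetate | CC(=O)OCC[C@@H](C)CC[C@H]1C(=C)CC[C@H]2C(C)(C)CCC[C@]12C | intermediate
7 | (13S)-labd-7-ene-15,17-diyl diacetate [(5S,9R,10S,13S)] | CC(=O)OCC[C@@H](C)CC[C@H]1C(COC(C)=O)=CC[C@H]2C(C)(C)CCC[C@]12C | target

**Totals**
Total steps: 4. Longest linear sequence: 4 (fully linear from sclareol).

**Three steps most likely to fail**

Step 4 (the new step). The risks are competing C9–H cleavage (giving the 8(9)-ene isomer), acetate attack at C7 (giving the 7-acetoxy-8(17)-ene), and low turnover with the hindered alkene. The known-chemistry fallback sets out from 6 and comes back at 7. Epoxidation of 6 from the open α face (m-chloroperbenzoic acid, NaHCO3, CH2Cl2, 0 °C) gives (13S)-8α,17-epoxylabdan-15-yl acetate F4. Lithium amide epoxide-to-allylic-alcohol isomerisation (LiNEt2, 6 equiv, Et2O, reflux; then K2CO3, MeOH to complete acetate cleavage) removes a C7 methylene hydrogen in preference to the C9 methine and gives (13S)-labd-7-ene-15,17-diol F5. Diacetylation (Ac2O, pyridine, DMAP, CH2Cl2, rt) gives 7.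

Step 1. The mildly acidic oxidant can ionise the 13-position and let the 8-OH close to manoyl oxides, lowering the yield of 2. The fallback sets out from 1 and comes back at 2, building the enal by cleavage and olefination instead of transposition. KMnO4 (MgSO4, acetone–water, 0 °C) cleaves the vinyl carbinol to 8α-hydroxy-14,15-dinorlabdan-13-one F1. Horner–Wadsworth–Emmons reaction with (EtO)2P(O)CH2CN (NaH, 1.0 equiv relative to the phosphonate so the 8-OH stays protonated, THF, 0 °C to rt) gives 8α-hydroxylabd-13-ene-15-nitrile F2 as an E/Z mixture. Reduction with i-Bu2AlH (toluene, −78 °C; aqueous tartaric acid work-up) gives 2.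

Step 2. The C13 selectivity (about 95:5) may not upgrade if the diol crystallises poorly, and the 8-OH could add reversibly to the iminium ion. The fallback sets out from 2 and comes back at 4, replacing iminium catalysis by directed hydrogenation of a geometrically pure allylic alcohol. The 13E isomer of 2 is separated on silica gel (the 13Z isomer is re-equilibrated with a trace of amine and recycled) and reduced (NaBH4, CeCl3·7H2O, MeOH, 0 °C) to (13E)-labd-13-ene-8α,15-diol F3. Hydrogenation (H2, 30 atm, Ru(OAc)2[(R)-BINAP] 1 mol%, MeOH, rt) gives 4 with 13S, in the same sense as geraniol to (S)-citronellol.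

**Further compounds**
F1 | step 1 | 8α-hydroxy-14,15-dinorlabdan-13-one | CC(=O)CC[C@H]1[C@](C)(O)CC[C@H]2C(C)(C)CCC[C@]12C
F2 | step 1 | 8α-hydroxylabd-13-ene-15-nitrile (13E/13Z mixture) | N#CC=C(C)CC[C@H]1[C@](C)(O)CC[C@H]2C(C)(C)CCC[C@]12C
F3 | step 2 | (13E)-labd-13-ene-8α,15-diol | OC/C=C(\C)CC[C@H]1[C@](C)(O)CC[C@H]2C(C)(C)CCC[C@]12C
F4 | step 4 | (13S)-8α,17-epoxylabdan-15-yl acetate | CC(=O)OCC[C@@H](C)CC[C@H]1[C@@]2(CO2)CC[C@H]3C(C)(C)CCC[C@]13C
F5 | step 4 | (13S)-labd-7-ene-15,17-diol | OCC[C@@H](C)CC[C@H]1C(CO)=CC[C@H]2C(C)(C)CCC[C@]12C
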